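## Retrosynthetic overview

1. The target is two flavanones joined C3–C3'' (unprimed: the 2,3-trans 4-methoxyphenyl unit; doubly primed: the 2'',3''-cis 4-hydroxyphenyl unit); the last operation removes five acetates from 11.
2. Key disconnection C2–C3: ring C of the methoxy unit (O1, C2, C3, C4, C4a, C8a) is the last ring closed, by hydrogen-atom abstraction from a p-methoxybenzyl aryl ether and 6-exo radical addition to an ene-1,4-dione; this isomerises 10 to 11 and sets C2, C3 and C3''.
3. Enabling feature: O1–C2(H)–C6H4OMe of that ring is a p-methoxybenzyl aryl ether in disguise (weak, hydridic benzylic C–H, made so by the 4'-methoxy group), and the C3–C3'' bond between the C4 and C4'' ketones is the reduced form of a C3=C3'' ene-1,4-dione.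
4. Ene-dione 10 comes from Mukaiyama aldol addition and dehydration of (2S)-naringenin triacetate 7 (ring C'' already present, C2'' the only source of chirality) with arylglyoxal 5.
5. Glyoxal 5 comes from phloroacetophenone 1 (diacetylation, Mitsunobu etherification with 4-methoxybenzyl alcohol 3, Riley oxidation); ring order: ring C'' (bought with naringenin), then ring C of the methoxy unit.

Key step: step 7

Remark on the chemistry: (2S)-naringenin 6 is assumed to be available in enantiopure form; if not, triacetate 7 would be upgraded by preparative chiral chromatography. Atom labels of the target (C2, C3, C4; C2'', C3'', C4'') are used for the corresponding atoms of all intermediates. The 2'',3''-cis arrangement is a kinetic one, so no base is used from step 5 onwards.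

## Route

Step 1
Reactants: 1 2',4',6'-trihydroxyacetophenone
Product: 2 1-(2,4-diacetoxy-6-hydroxyphenyl)ethan-1-one
Conditions: Ac2O (2.05 equiv), pyridine (2.5 equiv), CH2Cl2, −10 → 0 °C
Reagents that add atoms: acetic anhydride, CC(=O)OC(C)=O
Why: Regioselective O-acylation; the free 4-OH and then one ortho-OH should react, while the last ortho-OH is locked in a hydrogen bond to the ketone and is far less nucleophilic, the same selectivity as in the bis-alkylation and bis-silylation of phloroacetophenone.

Step 2
Reactants: 2 1-(2,4-diacetoxy-6-hydroxyphenyl)ethan-1-one; 3 4-methoxybenzyl alcohol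
Product: 4 1-[2,4-diacetoxy-6-(4-methoxybenzyloxy)phenyl]ethan-1-one
Conditions: PPh3, DIAD, THF, 0 °C → rt
Reagents that add atoms: none
Why: Mitsunobu etherification of the acidic ortho-acyl phenol with the alkoxyphosphonium salt of 3 under neutral conditions, which should leave the aryl acetates in place (carbonate bases would cleave or shift them).

Step 3
Reactants: 4 1-[2,4-diacetoxy-6-(4-methoxybenzyloxy)phenyl]ethan-1-one
Product: 5 2-[2,4-diacetoxy-6-(4-methoxybenzyloxy)phenyl]-2-oxoacetaldehyde
Conditions: SeO2 (1.3 equiv), 1,4-dioxane/H2O (30:1), 90 °C; then PhMe azeotrope (anhydrous glyoxal)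
Reagents that add atoms: selenium dioxide, O=[Se]=O
Why: Riley oxidation of an aryl methyl ketone to the arylglyoxal through the enol selenite ester; the ketone has a single enolisable position, and hindered 2,6-disubstituted acetophenones are known to undergo this oxidation.

Step 4
Reactants: 6 (2S)-naringenin
Product: 7 (2S)-naringenin 5,7,4'-triacetate
Conditions: Ac2O (4 equiv), pyridine, DMAP (5 mol%), CH2Cl2, 0 °C → rt
Reagents that add atoms: acetic anhydride, CC(=O)OC(C)=O
Why: Exhaustive O-acetylation under mild conditions that should not open the pyranone ring; the acetates make all three arene rings electron-poor and remove every phenolic O–H before the radical step.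

Step 5
Reactants: 7 (2S)-naringenin 5,7,4'-triacetate; 5 2-[2,4-diacetoxy-6-(4-methoxybenzyloxy)phenyl]-2-oxoacetaldehyde
Product: 9 (2S)-5,7-diacetoxy-2-(4-acetoxyphenyl)-3-{2-[2,4-diacetoxy-6-(4-methoxybenzyloxy)phenyl]-1-hydroxy-2-oxoethyl}chroman-4-one (diastereomer mixture at C3'' and at the carbinol carbon C3), via trimethylsilyl enol ether 8 (not isolated)
Conditions: TMSOTf (1.2 equiv), i-Pr2NEt (1.5 equiv), CH2Cl2, 0 °C; then 5, TMSOTf (1.0 equiv), −78 → −40 °C; then 1 M HCl, THF, 0 °C
Reagents that add atoms: none
Why: Soft enolisation gives enol silane 8 without a free enolate (no retro-oxa-Michael opening, C2'' untouched), and the silyl triflate then promotes a Mukaiyama aldol addition to the aldehyde carbon of 5, its more electrophilic carbonyl; both new stereocentres are erased in step 6.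

Step 6
Reactants: 9 aldol adduct
Product: 10 (2R,3E)-5,7-diacetoxy-2-(4-acetoxyphenyl)-3-{2-[2,4-diacetoxy-6-(4-methoxybenzyloxy)phenyl]-2-oxoethylidene}chroman-4-one (C2'' spatially unchanged; the descriptor changes only because the ylidene carbon now outranks the aryl group)
Conditions: Burgess reagent (1.5 equiv), PhMe, 50 °C; then I2 (2 mol%), CH2Cl2, rt
Reagents that add atoms: none
Why: Burgess syn-dehydration of a β-hydroxy ketone under non-basic conditions, followed by iodine-catalysed equilibration to the E isomer (aroyl group anti to C4''=O); base is avoided because the 2''-H is vinylogously acidic and migration of the double bond into ring C'' would erase the stereocentre.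

Step 7
Reactants: 10 (E)-ene-1,4-dione
Product: 11 (2S,3R)-5,7-diacetoxy-3-[(2S,3S)-5,7-diacetoxy-2-(4-acetoxyphenyl)-4-oxochroman-3-yl]-2-(4-methoxyphenyl)chroman-4-one
Conditions: (n-Bu4N)4[W10O32] (2 mol%), degassed MeCN (0.01 M), 390 nm LEDs, 20 °C
Reagents that add atoms: none
Why: Proposed new method: photoexcited [W10O32]4− should abstract a hydrogen atom from the OCH2 group of the single p-methoxybenzyl ether, the nucleophilic α-aryloxybenzyl radical (future C2) should add to C3 of the C3=C3'' ene-1,4-dione, and the tertiary α-keto radical at C3'' should take the hydrogen atom back from the reduced polyoxometalate, so that 10 is isomerised to 11 with no reagent consumed and two carbons that are both electrophilic in polar terms (C2 and C3) are joined. The closest known reaction types are the decatungstate-photocatalysed hydroalkylation of electron-poor alkenes with ethers and benzylic C–H donors (Giese addition, intermolecular) and 6-exo radical cyclisations onto enones that give chroman-4-ones; untested is the intramolecular use on an aryl benzyl ether to close a flavanone ring. Ring C of the methoxy unit closes in the 6-exo-trig radical mode by C2–C3 bond formation at the less substituted alkene carbon, the 7-endo alternative at fully substituted C3'' being disfavoured. C3 (R) is set by the alkene face: in the (E)-3-ylidene flavanone the 2''-aryl group is pseudoaxial (allylic 1,3-strain) and the tethered radical should add anti to it, and C2 (S) follows from a chair-like transition state with the 4-methoxyphenyl group pseudoequatorial, which gives the 2,3-trans ring. C3'' (S) is set when hydrogen is delivered to the planar C3'' radical (or a proton to its enol) anti to the 2''-aryl group, which leaves the new C3–C3'' bond cis to that aryl group, the kinetic arrangement that the target needs. The step needs site-selective hydrogen abstraction, retention of the E geometry and a medium that does not epimerise C3''; the first is secured by the 4-methoxy group (most hydridic, weakest C–H) and by acetates that make the 2''-H and all other sites electron-poor, the others by the thermodynamic preference for E and the neutral, base-free conditions.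

Step 8
Reactants: 11 pentaacetate
Product: 12 (2S,3R)-5,7-dihydroxy-3-[(2S,3S)-5,7-dihydroxy-2-(4-hydroxyphenyl)-4-oxochroman-3-yl]-2-(4-methoxyphenyl)chroman-4-one (target)
Conditions: HCl (1.25 M in MeOH), MeOH/CH2Cl2, 0 °C → rt
Reagents that add atoms: none
Why: Acid-catalysed transesterification of the five aryl acetates with methanol; without base no enolate should form at C3 or C3'', so neither retro-oxa-Michael ring opening nor loss of the kinetic 2'',3''-cis configuration is expected, and the methyl ether is inert.

## Compound list

1 | 2',4',6'-trihydroxyacetophenone (phloroacetophenone) | CC(=O)c1c(O)cc(O)cc1O | starting material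
2 | 1-(2,4-diacetoxy-6-hydroxyphenyl)ethan-1-one | CC(=O)Oc1cc(O)c(C(C)=O)c(OC(C)=O)c1 | intermediate
3 | 4-methoxybenzyl alcohol | COc1ccc(CO)cc1 | starting material
4 | 1-[2,4-diacetoxy-6-(4-methoxybenzyloxy)phenyl]ethan-1-one | CC(=O)Oc1cc(OCc2ccc(OC)cc2)c(C(C)=O)c(OC(C)=O)c1 | intermediate
5 | 2-[2,4-diacetoxy-6-(4-methoxybenzyloxy)phenyl]-2-oxoacetaldehyde | CC(=O)Oc1cc(OCc2ccc(OC)cc2)c(C(=O)C=O)c(OC(C)=O)c1 | intermediate
6 | (2S)-naringenin | C1C(=O)c2c(O)cc(O)cc2O[C@@H]1c1ccc(O)cc1 | starting material
7 | (2S)-naringenin 5,7,4'-triacetate | C1C(=O)c2c(OC(C)=O)cc(OC(C)=O)cc2O[C@@H]1c1ccc(OC(C)=O)cc1 | intermediate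
8 | (2S)-5,7-diacetoxy-2-(4-acetoxyphenyl)-4-(trimethylsilyloxy)-2H-chromene | C1=C(O[Si](C)(C)C)c2c(OC(C)=O)cc(OC(C)=O)cc2O[C@@H]1c1ccc(OC(C)=O)cc1 | intermediate (not isolated)
9 | (2S)-5,7-diacetoxy-2-(4-acetoxyphenyl)-3-{2-[2,4-diacetoxy-6-(4-methoxybenzyloxy)phenyl]-1-hydroxy-2-oxoethyl}chroman-4-one, diastereomer mixture | OC(C(=O)c1c(OCc2ccc(OC)cc2)cc(OC(C)=O)cc1OC(C)=O)C1C(=O)c2c(OC(C)=O)cc(OC(C)=O)cc2O[C@@H]1c1ccc(OC(C)=O)cc1 | intermediate
10 | (2R,3E)-5,7-diacetoxy-2-(4-acetoxyphenyl)-3-{2-[2,4-diacetoxy-6-(4-methoxybenzyloxy)phenyl]-2-oxoethylidene}chroman-4-one | O=C(/C=C1/C(=O)c2c(OC(C)=O)cc(OC(C)=O)cc2O[C@@H]1c1ccc(OC(C)=O)cc1)c1c(OCc2ccc(OC)cc2)cc(OC(C)=O)cc1OC(C)=O | intermediate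
11 | (2S,3R)-5,7-diacetoxy-3-[(2S,3S)-5,7-diacetoxy-2-(4-acetoxyphenyl)-4-oxochroman-3-yl]-2-(4-methoxyphenyl)chroman-4-one | COc1ccc([C@H]2Oc3cc(OC(C)=O)cc(OC(C)=O)c3C(=O)[C@@H]2[C@@H]2C(=O)c3c(OC(C)=O)cc(OC(C)=O)cc3O[C@@H]2c2ccc(OC(C)=O)cc2)cc1 | intermediate
12 | (2S,3R)-5,7-dihydroxy-3-[(2S,3S)-5,7-dihydroxy-2-(4-hydroxyphenyl)-4-oxochroman-3-yl]-2-(4-methoxyphenyl)chroman-4-one | COc1ccc([C@H]2Oc3cc(O)cc(O)c3C(=O)[C@@H]2[C@@H]2C(=O)c3c(O)cc(O)cc3O[C@@H]2c2ccc(O)cc2)cc1 | target

## Step count and risks

Total step count: 8. Longest linear sequence: 7 steps (1, 2, 3, 5, 6, 7, 8, from phloroacetophenone).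

Steps most likely to fail:

1. Step 7 (proposed new method). Several processes could compete with the cyclisation:
   - photochemical E/Z isomerisation of the ene-dione before ring closure, which would erode face selectivity at C3;
   - hydrogen abstraction at the 2''-H, leading to migration of the double bond into ring C'' or to later epimerisation of C2'';
   - direct excitation of the ortho-benzyloxy aryl ketone, with hydrogen shift to the carbonyl oxygen and Yang-type closure to a benzofuranol.

   Fallback: a polar two-step sequence of known reaction types, setting out from 10 and returning at 11. Conjugate reduction of the ene-1,4-dione (Zn dust, AcOH/THF, 0 °C) should give, by protonation of the C4'' enol anti to the 2''-aryl group, the 2'',3''-cis saturated 1,4-diketone (2S,3S)-5,7-diacetoxy-2-(4-acetoxyphenyl)-3-{2-[2,4-diacetoxy-6-(4-methoxybenzyloxy)phenyl]-2-oxoethyl}chroman-4-one F1. Oxidative cyclisation of F1 (DDQ, 2,6-dichloropyridine, LiClO4, 4 Å sieves, 1,2-dichloroethane, rt) would then remove hydride from the p-methoxybenzyl ether. The resulting aryloxy-stabilised benzylic cation should be trapped at C3 by the enol of the C4 ketone through a chair-like, 2,3-trans closure, as in oxidative cyclisations of p-methoxybenzyl ethers and the dehydrogenative coupling of benzyl ethers with ketones. Diastereocontrol at C3 relative to C3'' would have to be checked.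

2. Step 6. The exocyclic C3''=C3 double bond could migrate into ring C'' (giving the 3-phenacylflavone and erasing C2'') under warm or slightly basic dehydration conditions, and E/Z control could be incomplete.

   Fallback: elimination through a selenoxide instead of O-activation, setting out from 9 and returning at 10. Treatment of 9 with N-(phenylselanyl)phthalimide and PBu3 (THF, 0 °C) should replace the hydroxyl group and give the α-seleno ketone 5,7-diacetoxy-2-(4-acetoxyphenyl)-3-{2-[2,4-diacetoxy-6-(4-methoxybenzyloxy)phenyl]-2-oxo-1-(phenylselanyl)ethyl}chroman-4-one F2. Oxidation with H2O2 (CH2Cl2, 0 °C) should give the corresponding selenoxide F3, which is not isolated and should undergo syn-elimination towards the only β-hydrogen (3''-H) at or below room temperature in a neutral medium.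

3. Step 3. Hot aqueous selenous acid could over-oxidise the product to the arylglyoxylic acid, solvolyse the aryl acetates or cleave the p-methoxybenzyl ether.

   Fallback: halogenation followed by Kornblum oxidation, setting out from 4 and returning at 5. α-Bromination of 4 with PhNMe3Br3 (THF, 0 °C) should give 2-bromo-1-[2,4-diacetoxy-6-(4-methoxybenzyloxy)phenyl]ethan-1-one F4, which in DMSO with NaHCO3 at rt should be oxidised through the alkoxysulfonium salt to glyoxal 5.

Further compounds
F1 | step 7 | (2S,3S)-5,7-diacetoxy-2-(4-acetoxyphenyl)-3-{2-[2,4-diacetoxy-6-(4-methoxybenzyloxy)phenyl]-2-oxoethyl}chroman-4-one | O=C(C[C@@H]1C(=O)c2c(OC(C)=O)cc(OC(C)=O)cc2O[C@@H]1c1ccc(OC(C)=O)cc1)c1c(OCc2ccc(OC)cc2)cc(OC(C)=O)cc1OC(C)=O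
F2 | step 6 | 5,7-diacetoxy-2-(4-acetoxyphenyl)-3-{2-[2,4-diacetoxy-6-(4-methoxybenzyloxy)phenyl]-2-oxo-1-(phenylselanyl)ethyl}chroman-4-one (2S at C2'', diastereomer mixture) | O=C(c1c(OCc2ccc(OC)cc2)cc(OC(C)=O)cc1OC(C)=O)C([Se]c1ccccc1)C1C(=O)c2c(OC(C)=O)cc(OC(C)=O)cc2O[C@@H]1c1ccc(OC(C)=O)cc1
F3 | step 6 | selenoxide of F2 (not isolated) | O=C(c1c(OCc2ccc(OC)cc2)cc(OC(C)=O)cc1OC(C)=O)C([Se](=O)c1ccccc1)C1C(=O)c2c(OC(C)=O)cc(OC(C)=O)cc2O[C@@H]1c1ccc(OC(C)=O)cc1
F4 | step 3 | 2-bromo-1-[2,4-diacetoxy-6-(4-methoxybenzyloxy)phenyl]ethan-1-one | CC(=O)Oc1cc(OCc2ccc(OC)cc2)c(C(=O)CBr)c(OC(C)=O)c1
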